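**Plan**
1. Retrosynthesis: remove the 2'-O-benzyl group, place a helper OH on C2 (lactol level), then cut ring C at O1–C2 and at C4–C4a together. This leaves 2,3-dimethoxyhydroquinone and 2-(2-benzyloxy-3,4-dimethoxyphenyl)acrolein.
2. Enabling feature: on ring A, O1 (on C8a) and the 6-OH are para, with the 7,8-dimethoxy pair between them. Ring A is therefore a C2v-symmetric hydroquinone whose two OH groups and two free CH positions are equivalent. C4a is ortho to O1 and para to the 7-OMe, hence nucleophilic, and C2–C3–C4 with ring B on the middle carbon is the skeleton of an α-arylacrolein.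
3. Forward: rings A and B are bought. The enal comes from the ring B aldehyde by one-carbon homologation and α-methylenation, and the hydroquinone from 2,3-dimethoxyphenol via the quinone. Ring C, the only ring made, arises when the halves are joined in an amine-catalysed Friedel–Crafts addition/enamine protonation/lactolisation cascade.
4. Stereochemistry: C3, the only stereocentre, is set in that cascade by catalyst-controlled protonation of a planar enamine. The helper OH then leaves by ionic hydrogenation and the benzyl group by hydrogenolysis, and neither step touches C3.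

Key step: step 6

Remark on numbering: isoflavan numbering is used (O1, C2, C3, C4, C4a, C5–C8, C8a for rings C and A; primed numbers for ring B). The target is the 3S isomer.
Assumption: the sense of induction of the diamine catalyst on this substrate pair is not known. The route is written for the antipode that gives 3S; both antipodes are accessible from L- and D-tert-leucine.

Step 1
Reactants: 1 2-hydroxy-3,4-dimethoxybenzaldehyde
Product: 2 2-(benzyloxy)-3,4-dimethoxybenzaldehyde
Conditions: BnBr, K2CO3, DMF, 60 °C
Reagents that add atoms: benzyl bromide BrCc1ccccc1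
Why: Williamson ether synthesis at the only acidic site; the benzyl group keeps the later enal from closing onto the 2'-oxygen and leaves by hydrogenolysis at the end.

Step 2
Reactants: 2 2-(benzyloxy)-3,4-dimethoxybenzaldehyde
Product: 4 [2-(benzyloxy)-3,4-dimethoxyphenyl]acetaldehyde, via enol ether 3 (not isolated)
Conditions: MeOCH2PPh3Cl, KOtBu, THF, 0 °C to rt; then 2 M aq. HCl, THF, 40 °C
Reagents that add atoms: (methoxymethyl)triphenylphosphonium chloride COC[P+](c1ccccc1)(c1ccccc1)c1ccccc1.[Cl-]; water O
Why: Wittig methoxymethylenation followed by acid hydrolysis of the enol ether is the standard one-carbon homologation of a non-enolisable aryl aldehyde, and the benzyl and methyl ethers are inert to both stages.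

Step 3
Reactants: 4 [2-(benzyloxy)-3,4-dimethoxyphenyl]acetaldehyde
Product: 5 2-[2-(benzyloxy)-3,4-dimethoxyphenyl]prop-2-enal
Conditions: 37% aq. HCHO, pyrrolidine (10 mol %), EtCO2H (10 mol %), iPrOH, 45 °C; kept as a cold dilute solution with a trace of BHT and used fresh
Reagents that add atoms: formaldehyde C=O
Why: organocatalytic Mannich condensation (α-methylenation of an aldehyde), in which the enamine of 4 adds to formaldehyde-derived iminium and the amine is eliminated to give the 1,1-disubstituted enal.

Step 4
Reactants: 6 2,3-dimethoxyphenol
Product: 7 2,3-dimethoxy-1,4-benzoquinone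
Conditions: O2 (1 atm), Co(salen) (5 mol %), DMF, rt
Reagents that add atoms: dioxygen O=O
Why: cobalt–salen-catalysed aerobic oxidation of a phenol with a free para position, which delivers the para-quinone and thereby installs the oxygen that becomes either O1 or the 6-OH.

Step 5
Reactants: 7 2,3-dimethoxy-1,4-benzoquinone
Product: 8 2,3-dimethoxybenzene-1,4-diol
Conditions: H2 (1 atm), Pd/C, EtOAc, rt; filtered under argon and used at once
Reagents that add atoms: none
Why: catalytic hydrogenation of a quinone to its hydroquinone is fast and clean, and leaves no salts that could disturb the amine catalysis of the next step.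

Step 6
Reactants: 5 2-[2-(benzyloxy)-3,4-dimethoxyphenyl]prop-2-enal; 8 2,3-dimethoxybenzene-1,4-diol
Product: 10 (3S)-3-[2-(benzyloxy)-3,4-dimethoxyphenyl]-7,8-dimethoxy-3,4-dihydro-2H-chromene-2,6-diol (mixture of C2 anomers), via open-chain aldehyde 9 (not isolated)
Conditions: N1,N1-diethyl-3,3-dimethylbutane-1,2-diamine·TfOH (20 mol %, the antipode that gives 3S), 8 (2.5 equiv), 5 added slowly by syringe pump, degassed CH2Cl2, 0 °C, argon; excess 8 washed out with water, crude 10 carried on
Reagents that add atoms: none
Why: Proposed new method: the primary amine of the catalyst condenses with enal 5 to an α-aryl iminium ion, a free ring CH of 8 (ortho to OH, para to OMe) adds to its unsubstituted β-CH2 in a Friedel–Crafts conjugate addition (C4–C4a), the released proton is parked on the neighbouring tertiary amine, and this ammonium N–H protonates the enamine at C3 before hydrolysis frees aldehyde 9, which the flanking phenol captures as lactol 10 (O1–C2). The closest known reaction types are the primary-amine-catalysed Friedel–Crafts addition of indoles to α-substituted acroleins with enantioselective enamine protonation and the iminium-catalysed Friedel–Crafts/hemiacetalisation [3+3] cascade of naphthols and electron-rich phenols with enals, and what is new is their union on a hydroquinone and an α-arylacrolein. Ring C closes by 6-exo-trig addition of O1–H to the aldehyde carbon. C3 is controlled by the catalyst, because the proton is delivered intramolecularly to the enamine face that the tert-butyl group leaves open, whereas C2 forms as an anomeric mixture of no consequence since it becomes CH2 in step 7. Site selectivity needs no control, because the C2v symmetry of 8 makes both CH positions and both OH groups equivalent and leaves the unused OH as the free 6-OH, and O-attack on the iminium ion is reversible (retro-oxa-Michael) while C-attack is sealed by rearomatisation and ring closure. A second annulation at C5 of 10 and self-condensation of 5 are held back by the excess of 8 and the slow addition of 5, and lactol formation keeps the α-aryl aldehyde away from renewed enamine formation, which protects the new stereocentre.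

Step 7
Reactants: 10 (3S)-3-[2-(benzyloxy)-3,4-dimethoxyphenyl]-7,8-dimethoxy-3,4-dihydro-2H-chromene-2,6-diol
Product: 11 (3S)-3-[2-(benzyloxy)-3,4-dimethoxyphenyl]-7,8-dimethoxy-3,4-dihydro-2H-chromen-6-ol
Conditions: Et3SiH (3 equiv), BF3·OEt2 (1.5 equiv), CH2Cl2, −78 to −40 °C
Reagents that add atoms: none
Why: ionic hydrogenation of a lactol, in which BF3 ionises the anomeric OH to the O1-stabilised oxocarbenium ion and the excess silane should trap it at C2 at low temperature before it can lose H3, so that O1–C2 stays intact and C3 keeps its configuration.

Step 8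
Reactants: 11 (3S)-3-[2-(benzyloxy)-3,4-dimethoxyphenyl]-7,8-dimethoxy-3,4-dihydro-2H-chromen-6-ol
Product: 12 (3S)-3-(2-hydroxy-3,4-dimethoxyphenyl)-7,8-dimethoxy-3,4-dihydro-2H-chromen-6-ol (target)
Conditions: H2 (1 atm), Pd/C, EtOAc/MeOH, rt, work-up under argon
Reagents that add atoms: none
Why: hydrogenolysis of a benzyl aryl ether; the only benzylic C–O bond is that of the protecting group (O1–C2 is not benzylic and C4 carries no heteroatom), so ring C and C3 are left untouched.

**Compound list**
1 | 2-hydroxy-3,4-dimethoxybenzaldehyde | COc1ccc(C=O)c(O)c1OC | starting material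
2 | 2-(benzyloxy)-3,4-dimethoxybenzaldehyde | COc1ccc(C=O)c(OCc2ccccc2)c1OC | intermediate
3 | 2-(benzyloxy)-3,4-dimethoxy-1-(2-methoxyethenyl)benzene (E/Z mixture, not isolated) | COC=Cc1ccc(OC)c(OC)c1OCc1ccccc1 | intermediate
4 | [2-(benzyloxy)-3,4-dimethoxyphenyl]acetaldehyde | COc1ccc(CC=O)c(OCc2ccccc2)c1OC | intermediate
5 | 2-[2-(benzyloxy)-3,4-dimethoxyphenyl]prop-2-enal | COc1ccc(C(=C)C=O)c(OCc2ccccc2)c1OC | intermediate
6 | 2,3-dimethoxyphenol | COc1cccc(O)c1OC | starting material
7 | 2,3-dimethoxy-1,4-benzoquinone | COC1=C(OC)C(=O)C=CC1=O | intermediate
8 | 2,3-dimethoxybenzene-1,4-diol | COc1c(O)ccc(O)c1OC | intermediate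
9 | (2S)-2-[2-(benzyloxy)-3,4-dimethoxyphenyl]-3-(2,5-dihydroxy-3,4-dimethoxyphenyl)propanal (not isolated) | COc1ccc([C@@H](C=O)Cc2cc(O)c(OC)c(OC)c2O)c(OCc2ccccc2)c1OC | intermediate
10 | (3S)-3-[2-(benzyloxy)-3,4-dimethoxyphenyl]-7,8-dimethoxy-3,4-dihydro-2H-chromene-2,6-diol (C2 anomers) | COc1ccc([C@H]2C(O)Oc3c(cc(O)c(OC)c3OC)C2)c(OCc2ccccc2)c1OC | intermediate
11 | (3S)-3-[2-(benzyloxy)-3,4-dimethoxyphenyl]-7,8-dimethoxy-3,4-dihydro-2H-chromen-6-ol | COc1ccc([C@H]2COc3c(cc(O)c(OC)c3OC)C2)c(OCc2ccccc2)c1OC | intermediate
12 | (3S)-3-(2-hydroxy-3,4-dimethoxyphenyl)-7,8-dimethoxy-3,4-dihydro-2H-chromen-6-ol | COc1ccc([C@H]2COc3c(cc(O)c(OC)c3OC)C2)c(O)c1OC | target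

Total step count: 8. Longest linear sequence: 6 (steps 1, 2, 3, 6, 7, 8).

**Steps most likely to fail**

Step 6 (Proposed new method). The C-alkylation may be too slow against dimerisation of the enal. The facial selectivity of the enamine protonation may be poor. The lactol may lose water to the achiral 4H-chromene or be re-enaminated, with erosion of configuration.
The fallback uses known chemistry and sets out from 5 and 8. Heating the two with PhB(OH)2 and AcOH in toluene with azeotropic removal of water should give 3-[2-(benzyloxy)-3,4-dimethoxyphenyl]-7,8-dimethoxy-2H-chromen-6-ol F1. The sequence is boron-templated ortho-hydroxyalkylation at the aldehyde carbon, loss of the template and oxa-6π ring closure. It forms the same two ring C bonds in one operation, with the roles of the two termini exchanged.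
Asymmetric hydrogenation of the trisubstituted C3=C4 bond follows, with H2 (50 bar), [Ir(cod)(tBu-PHOX)][B(3,5-(CF3)2C6H3)4] (1 mol %), CH2Cl2, rt, and the ligand antipode chosen for 3S. This reaction type is established for 3-aryl-2H-chromenes. It sets C3 and returns to the route at 11.

Step 7. The oxocarbenium ion may reversibly lose H3 to give the 4H-chromene, which would scramble C3. The Lewis acid may also partly remove the benzyl group.
The fallback sets out from 10. NaBH4 in MeOH at 0 °C intercepts the open form quickly and should give 5-{(2S)-2-[2-(benzyloxy)-3,4-dimethoxyphenyl]-3-hydroxypropyl}-2,3-dimethoxybenzene-1,4-diol F2, in which C3 is no longer next to a carbonyl group. A Mitsunobu etherification (PPh3, DIAD, dilute THF, 0 °C) then closes ring C through the only phenol within reach (6-exo-tet) and returns to the route at 11.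

Step 3. Aldehyde 4 may undergo self-aldol condensation, and enal 5 may undergo hetero-Diels–Alder dimerisation or polymerisation on concentration.
The fallback avoids 5 altogether and sets out from 4 and 8. Me2NCH(OMe)2 in toluene at 80 °C converts 4 into the stable 2-[2-(benzyloxy)-3,4-dimethoxyphenyl]-3-(dimethylamino)prop-2-enal F3, an arylmalondialdehyde equivalent. Condensation of this with 8 in HCl/AcOH at rt should give 3-[2-(benzyloxy)-3,4-dimethoxyphenyl]-6-hydroxy-7,8-dimethoxychromenylium chloride F4, again with both ring C bonds made in one operation. NaBH4 in THF/EtOH at 0 °C should add hydride mainly at C2 to give the 2H-chromene F1. The iridium-catalysed asymmetric hydrogenation described above then returns to the route at 11.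

**Further compounds**
F1 | step 6 | 3-[2-(benzyloxy)-3,4-dimethoxyphenyl]-7,8-dimethoxy-2H-chromen-6-ol | COc1ccc(C2=Cc3cc(O)c(OC)c(OC)c3OC2)c(OCc2ccccc2)c1OC
F2 | step 7 | 5-{(2S)-2-[2-(benzyloxy)-3,4-dimethoxyphenyl]-3-hydroxypropyl}-2,3-dimethoxybenzene-1,4-diol | COc1ccc([C@@H](CO)Cc2cc(O)c(OC)c(OC)c2O)c(OCc2ccccc2)c1OC
F3 | step 3 | 2-[2-(benzyloxy)-3,4-dimethoxyphenyl]-3-(dimethylamino)prop-2-enal | CN(C)C=C(C=O)c1ccc(OC)c(OC)c1OCc1ccccc1
F4 | step 3 | 3-[2-(benzyloxy)-3,4-dimethoxyphenyl]-6-hydroxy-7,8-dimethoxychromenylium chloride | COc1ccc(-c2cc3cc(O)c(OC)c(OC)c3[o+]c2)c(OCc2ccccc2)c1OC.[Cl-]
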